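**Retrosynthetic overview**
1. The target is reached from its tris-MOM ether by acidic removal of the three MOM groups; rings A (from 5-fluororesorcinol) and B (from vanillin) are bought, and ring C is the only ring formed, last.
2. Ring C is made in one flask from an aryl enol silane and O-MOM-vanillin: the C-2–C-3 bond by a catalytic asymmetric Mukaiyama aldol, then the O-1–C-8a bond by fluoride-triggered ipso substitution of fluorine.
3. Enabling feature: the C-4 carbonyl of ring C lies 1,3 to O-1 (aldol retron) and ortho to C-8a of ring A. The same ketone therefore supplies the C-3 nucleophile and activates a C-8a–F bond, and the C-5 and C-7 oxygens are meta to C-8a and do not deactivate it.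
4. The enol silane comes from 5-fluororesorcinol by Houben–Hoesch acetylation next to fluorine, MOM protection, enol silylation (which also masks the ketone) and metalation/prenylation at the second fluorine-flanked carbon.
5. Because only the fluorine-bearing carbon can become C-8a, the prenyl group is fixed at C-8.

Key step: step 6

Assumption: flavanone numbering is used for ring-C compounds, and the oxazaborolidinone from N-tosyl-(R)-tryptophan is taken to leave the Si face of a boron-bound aryl aldehyde open (the S-tryptophan catalyst the Re face); if the sense proved opposite, the enantiomeric catalyst would be used.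

**Route**

Step 1
Reactants: 1 5-fluororesorcinol (5-fluorobenzene-1,3-diol)
Product: 3 1-(2-fluoro-4,6-dihydroxyphenyl)ethan-1-one, via ketiminium chloride 2 (not isolated)
Conditions: MeCN, HCl (g), ZnCl2 (cat.), Et2O, 0 °C to rt; then H2O, 100 °C
Reagents that add atoms: acetonitrile CC#N; water O
Why: Houben–Hoesch acylation, in which the nitrilium ion should attack the carbon para to one hydroxyl and ortho to the other (the fluorine-flanked position, as in the acetylation of orcinol) rather than the hindered carbon between the hydroxyls, and the ketiminium salt is hydrolysed by hot water.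

Step 2
Reactants: 3 1-(2-fluoro-4,6-dihydroxyphenyl)ethan-1-one
Product: 4 1-[2-fluoro-4,6-bis(methoxymethoxy)phenyl]ethan-1-one
Conditions: MOMCl, i-Pr2NEt, CH2Cl2, 0 to 40 °C
Reagents that add atoms: chloromethyl methyl ether COCCl
Why: Williamson-type O-alkylation of both phenols, with excess reagent and warming to bring the hydrogen-bonded ortho-hydroxyl to completion; the amine base should not enolise the ketone.

Step 3
Reactants: 4 1-[2-fluoro-4,6-bis(methoxymethoxy)phenyl]ethan-1-one
Product: 6 triethyl({1-[2-fluoro-4,6-bis(methoxymethoxy)phenyl]ethenyl}oxy)silane, via potassium enolate 5 (not isolated)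
Conditions: KN(SiMe3)2, THF, −78 °C; Et3SiCl, −78 to 0 °C
Reagents that add atoms: chlorotriethylsilane CC[Si](CC)(CC)Cl
Why: Silyl enol ether formation by kinetic deprotonation of the only enolisable position and O-silylation of the potassium enolate; the enol silane masks the ketone against the base of step 4 and is the nucleophile of step 6.

Step 4
Reactants: 6 triethyl({1-[2-fluoro-4,6-bis(methoxymethoxy)phenyl]ethenyl}oxy)silane
Product: 9 triethyl({1-[2-fluoro-4,6-bis(methoxymethoxy)-3-(3-methylbut-2-en-1-yl)phenyl]ethenyl}oxy)silane, via aryllithium 7 (not isolated), via arylcopper 8 (not isolated)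
Conditions: lithium 2,2,6,6-tetramethylpiperidide (LiTMP), THF, −78 °C; CuBr·SMe2, −78 °C; prenyl bromide, −78 to −20 °C
Reagents that add atoms: 1-bromo-3-methylbut-2-ene (prenyl bromide) CC(C)=CCBr
Why: Directed ortho-metalation under acidity control, in which the hindered lithium amide should remove the most acidic ring proton (flanked by fluorine and a MOM-oxy group, not the one between the two MOM-oxy groups that a coordinating alkyllithium would favour), followed by transmetalation to copper (which also suppresses loss of LiF to an aryne) and allylation at the primary carbon of prenyl bromide.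

Step 5
Reactants: 10 vanillin (4-hydroxy-3-methoxybenzaldehyde)
Product: 11 3-methoxy-4-(methoxymethoxy)benzaldehyde
Conditions: MOMCl, i-Pr2NEt, CH2Cl2, 0 °C to rt
Reagents that add atoms: chloromethyl methyl ether COCCl
Why: Williamson-type O-alkylation of the phenol; the MOM cap keeps the 4'-oxygen from becoming a phenoxide during step 6.

Step 6
Reactants: 9 triethyl({1-[2-fluoro-4,6-bis(methoxymethoxy)-3-(3-methylbut-2-en-1-yl)phenyl]ethenyl}oxy)silane; 11 3-methoxy-4-(methoxymethoxy)benzaldehyde
Product: 14 (2S)-2-[3-methoxy-4-(methoxymethoxy)phenyl]-5,7-bis(methoxymethoxy)-8-(3-methylbut-2-en-1-yl)-2,3-dihydro-4H-chromen-4-one, via silyl aldol ether 12 (not isolated), via cesium alkoxide 13 (not isolated)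
Conditions: oxazaborolidinone from N-tosyl-(R)-tryptophan and 3,5-(CF3)2C6H3B(OH)2 (10 mol %), EtCN, −78 °C; then CsF, 18-crown-6, DMF, −78 to 0 °C, same flask
Reagents that add atoms: none
Why: Proposed new method: the boron of the oxazaborolidinone binds the aldehyde oxygen of 11 anti to the aryl group while the indole covers one face, so enol silane 9 should add through an open Mukaiyama transition state to the exposed Si face with transfer of the silyl group to the new oxygen, which sets C-2 as S under catalyst control and gives 12 (closest known type: oxazaborolidinone-catalysed Mukaiyama aldol of aryl methyl ketone enol silanes with aromatic aldehydes). Fluoride then takes the triethylsilyl group from 12, and alkoxide 13 adds to C-8a, the fluorine-bearing carbon ortho to the C-4 carbonyl, to give an anionic σ-adduct held as the C-4 enolate, which expels fluoride (SNAr; closest known types: base-mediated closure of 1-(2-fluoroaryl)-1,3-diketones to chromones and fluoride-catalysed arylation of silyl ethers by aryl fluorides); what is new is running both events in one flask on a β-silyloxy ketone so that ring C and its stereocenter arise together. Ring C closes in 6-endo-trig mode, the alkoxide adding to the C-8a end of the ketone-conjugated C-4a=C-8a bond, and the expelled fluoride returns to desilylate the next molecule of 12, so fluoride is not consumed. The closure makes the O-1–C-8a bond and leaves the four bonds at C-2 untouched, so the configuration set in the aldol event should be carried through unchanged. Regioselectivity is fixed because only the fluorine-bearing carbon can become C-8a, which places the prenyl group at C-8 and excludes the 6-prenyl isomer that a phenol-based closure could give. The step needs cyclisation to outrun retro-aldol cleavage and E1cB elimination of the alkoxide; this rests on the ortho-acyl activation, the meta position of both MOM-oxy groups relative to C-8a, the crown-separated cesium counter-ion at low temperature, and the MOM cap on the 4'-oxygen that blocks quinone-methide ionisation at C-2.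

Step 7
Reactants: 14 (2S)-2-[3-methoxy-4-(methoxymethoxy)phenyl]-5,7-bis(methoxymethoxy)-8-(3-methylbut-2-en-1-yl)-2,3-dihydro-4H-chromen-4-one
Product: 15 (2S)-5,7-dihydroxy-2-(4-hydroxy-3-methoxyphenyl)-8-(3-methylbut-2-en-1-yl)-2,3-dihydro-4H-chromen-4-one (CNP0266453.1)
Conditions: HCl (3 M aq.), MeOH, 40 °C
Reagents that add atoms: none
Why: Acid-catalysed acetal exchange (methanolysis of the three aryl MOM ethers) under conditions that should be too mild to add the 7-hydroxyl across the prenyl double bond or to open ring C, so the S centre at C-2 is expected to survive.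

**Compound list**
1 | 5-fluororesorcinol (5-fluorobenzene-1,3-diol) | Oc1cc(O)cc(F)c1 | starting material
2 | 1-(2-fluoro-4,6-dihydroxyphenyl)ethan-1-iminium chloride | CC(=[NH2+])c1c(O)cc(O)cc1F.[Cl-] | intermediate
3 | 1-(2-fluoro-4,6-dihydroxyphenyl)ethan-1-one | CC(=O)c1c(O)cc(O)cc1F | intermediate
4 | 1-[2-fluoro-4,6-bis(methoxymethoxy)phenyl]ethan-1-one | CC(=O)c1c(OCOC)cc(OCOC)cc1F | intermediate
5 | potassium 1-[2-fluoro-4,6-bis(methoxymethoxy)phenyl]ethen-1-olate | C=C([O-])c1c(OCOC)cc(OCOC)cc1F.[K+] | intermediate
6 | triethyl({1-[2-fluoro-4,6-bis(methoxymethoxy)phenyl]ethenyl}oxy)silane | C=C(O[Si](CC)(CC)CC)c1c(OCOC)cc(OCOC)cc1F | intermediate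
7 | aryllithium of 6, lithiated at the ring carbon between fluorine and the 4-MOM-oxy group | C=C(O[Si](CC)(CC)CC)c1c(OCOC)cc(OCOC)c([Li])c1F | intermediate
8 | arylcopper corresponding to 7 | C=C(O[Si](CC)(CC)CC)c1c(OCOC)cc(OCOC)c([Cu])c1F | intermediate
9 | triethyl({1-[2-fluoro-4,6-bis(methoxymethoxy)-3-(3-methylbut-2-en-1-yl)phenyl]ethenyl}oxy)silane | C=C(O[Si](CC)(CC)CC)c1c(OCOC)cc(OCOC)c(CC=C(C)C)c1F | intermediate
10 | vanillin (4-hydroxy-3-methoxybenzaldehyde) | COc1cc(C=O)ccc1O | starting material
11 | 3-methoxy-4-(methoxymethoxy)benzaldehyde | COCOc1ccc(C=O)cc1OC | intermediate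
12 | (3S)-1-[2-fluoro-4,6-bis(methoxymethoxy)-3-(3-methylbut-2-en-1-yl)phenyl]-3-[3-methoxy-4-(methoxymethoxy)phenyl]-3-[(triethylsilyl)oxy]propan-1-one | COCOc1ccc([C@@H](O[Si](CC)(CC)CC)CC(=O)c2c(OCOC)cc(OCOC)c(CC=C(C)C)c2F)cc1OC | intermediate
13 | cesium (1S)-3-[2-fluoro-4,6-bis(methoxymethoxy)-3-(3-methylbut-2-en-1-yl)phenyl]-1-[3-methoxy-4-(methoxymethoxy)phenyl]-3-oxopropan-1-olate | COCOc1ccc([C@@H]([O-])CC(=O)c2c(OCOC)cc(OCOC)c(CC=C(C)C)c2F)cc1OC.[Cs+] | intermediate
14 | (2S)-2-[3-methoxy-4-(methoxymethoxy)phenyl]-5,7-bis(methoxymethoxy)-8-(3-methylbut-2-en-1-yl)-2,3-dihydro-4H-chromen-4-one | COCOc1ccc([C@@H]2CC(=O)c3c(OCOC)cc(OCOC)c(CC=C(C)C)c3O2)cc1OC | intermediate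
15 | (2S)-5,7-dihydroxy-2-(4-hydroxy-3-methoxyphenyl)-8-(3-methylbut-2-en-1-yl)-2,3-dihydro-4H-chromen-4-one | COc1cc([C@@H]2CC(=O)c3c(O)cc(O)c(CC=C(C)C)c3O2)ccc1O | target

**Step count**
Total steps: 7. Longest linear sequence: 6 (steps 1, 2, 3, 4, 6, 7).

**Steps most likely to fail**

Step 6. After desilylation the alkoxide may fragment by retro-aldol and recombine (erosion of enantiopurity), or lose its oxygen by E1cB elimination, faster than it closes onto C-8a; the silyl-transfer aldol may also be slow on the doubly ortho-substituted enol silane. The fallback sets out from 9 and returns at 15, using known chemistry only. Mild hydrolysis of the enol silane (AcOH, THF, H2O, rt) gives 1-[2-fluoro-4,6-bis(methoxymethoxy)-3-(3-methylbut-2-en-1-yl)phenyl]ethan-1-one F1. Acetohydroxamic acid with K2CO3 in DMSO at 80 °C (a hydroxide surrogate in SNAr) replaces the fluorine, giving the ortho-hydroxy ketone F2. DMF dimethyl acetal at 90 °C gives the enaminone F3, which closes on brief treatment with AcOH to 5,7-bis(methoxymethoxy)-8-(3-methylbut-2-en-1-yl)-4H-chromen-4-one F4. Asymmetric conjugate addition of (4-hydroxy-3-methoxyphenyl)boronic acid follows, with Pd(OCOCF3)2 and the t-BuPyOx enantiomer that leads to the 2S series, in aqueous ClCH2CH2Cl at 60 °C without added base. It should give (2S)-2-(4-hydroxy-3-methoxyphenyl)-5,7-bis(methoxymethoxy)-8-(3-methylbut-2-en-1-yl)-2,3-dihydro-4H-chromen-4-one F5, which enters the conditions of step 7 to give 15.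

Step 4. Metalation may go to the carbon between the two MOM-oxy groups under coordination control, may be incomplete, or the organocopper may be allylated at the tertiary terminus of the prenyl unit. The fallback sets out from 3 and returns at 9, with regiochemistry fixed by electrophilic substitution instead of metalation. NBS in MeCN at 0 °C should brominate para to the hydrogen-bonded hydroxyl and ortho to the free one, that is at the fluorine-flanked carbon, to give 1-(3-bromo-2-fluoro-4,6-dihydroxyphenyl)ethan-1-one F6. MOMCl and i-Pr2NEt give the bis-MOM ether F7. Suzuki–Miyaura coupling with 3-methylbut-2-enylboronic acid pinacol ester (Pd(OAc)2, a bulky biarylphosphine chosen for coupling at the primary allyl terminus, K3PO4, THF/H2O) gives the prenyl ketone F1, and KN(SiMe3)2/Et3SiCl as in step 3 gives 9.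

Step 7. Acid may add the 7-hydroxyl or methanol across the prenyl double bond, or ionise the benzylic C-2–O bond, leading to chroman formation or partial racemisation. The fallback sets out from 14 and returns at 15, exchanging the protecting groups under buffered aprotic conditions instead of solvolysing them with Brønsted acid. TMSOTf with 2,2'-bipyridyl in CH2Cl2 at 0 °C converts the three aryl MOM ethers into trimethylsilyl ethers, giving (2S)-2-[3-methoxy-4-(trimethylsilyloxy)phenyl]-8-(3-methylbut-2-en-1-yl)-5,7-bis(trimethylsilyloxy)-2,3-dihydro-4H-chromen-4-one F8. Neutral hydrolysis (MeOH/H2O, rt) then frees the phenols to give 15.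

**Further compounds**
F1 | step 6 | 1-[2-fluoro-4,6-bis(methoxymethoxy)-3-(3-methylbut-2-en-1-yl)phenyl]ethan-1-one | CC(=O)c1c(OCOC)cc(OCOC)c(CC=C(C)C)c1F
F2 | step 6 | 1-[2-hydroxy-4,6-bis(methoxymethoxy)-3-(3-methylbut-2-en-1-yl)phenyl]ethan-1-one | CC(=O)c1c(OCOC)cc(OCOC)c(CC=C(C)C)c1O
F3 | step 6 | (2E)-3-(dimethylamino)-1-[2-hydroxy-4,6-bis(methoxymethoxy)-3-(3-methylbut-2-en-1-yl)phenyl]prop-2-en-1-one | CN(C)/C=C/C(=O)c1c(OCOC)cc(OCOC)c(CC=C(C)C)c1O
F4 | step 6 | 5,7-bis(methoxymethoxy)-8-(3-methylbut-2-en-1-yl)-4H-chromen-4-one | O=c1ccoc2c(CC=C(C)C)c(OCOC)cc(OCOC)c12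
F5 | step 6 | (2S)-2-(4-hydroxy-3-methoxyphenyl)-5,7-bis(methoxymethoxy)-8-(3-methylbut-2-en-1-yl)-2,3-dihydro-4H-chromen-4-one | COc1cc([C@@H]2CC(=O)c3c(OCOC)cc(OCOC)c(CC=C(C)C)c3O2)ccc1O
F6 | step 4 | 1-(3-bromo-2-fluoro-4,6-dihydroxyphenyl)ethan-1-one | CC(=O)c1c(O)cc(O)c(Br)c1F
F7 | step 4 | 1-[3-bromo-2-fluoro-4,6-bis(methoxymethoxy)phenyl]ethan-1-one | CC(=O)c1c(OCOC)cc(OCOC)c(Br)c1F
F8 | step 7 | (2S)-2-[3-methoxy-4-(trimethylsilyloxy)phenyl]-8-(3-methylbut-2-en-1-yl)-5,7-bis(trimethylsilyloxy)-2,3-dihydro-4H-chromen-4-one | COc1cc([C@@H]2CC(=O)c3c(O[Si](C)(C)C)cc(O[Si](C)(C)C)c(CC=C(C)C)c3O2)ccc1O[Si](C)(C)C
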